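**Retrosynthetic overview**

1. Target ⇐ its octamethyl ether (global O‑demethylation) ⇐ Heck attachment of the 4‑methoxystyryl arm to a ring‑A aryl chloride, placed after all light‑driven steps.
2. Both C3–aryl bonds (C3 of unit 2 to the 3,5‑dimethoxyphenyl ring; C3 of unit 1 to C6 of unit 2) ⇐ visible‑light iridium/nickel decarboxylative arylation of 2‑aryl‑2,3‑dihydrobenzofuran‑3‑carboxylic acids; each C3 centre is set trans by its bought C2 neighbour.
3. Both dihydrobenzofuran rings ⇐ flavanones by an iodide‑mediated anodic ring contraction (1,2‑shift of ring A from C4 to C3).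
4. (2S)‑Flavanone = hesperetin (C2 of unit 2 bought); (2R)‑flavanone ⇐ methyl (2R,3S)‑3‑(4‑methoxyphenyl)glycidate (C2 of unit 1 bought) by aryllithium acylation, SmI2 epoxide opening and SNAr ring closure.
5. Ring order: pyranone of the (2R)‑flavanone → furan ring of unit 2 and furan ring of unit 1 (ring contractions) → no further rings.

Unit 1 is the dihydrobenzofuran carrying the styryl arm and the 4‑hydroxyphenyl group (2R,3R). Unit 2 is the one carrying the catechol and resorcinol rings (2S,3S). Both are trans.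

Assumption: (2S)‑hesperetin (aglycone of the citrus flavonoid hesperidin) and methyl (2R,3S)‑3‑(4‑methoxyphenyl)glycidate (the bulk diltiazem intermediate) are bought as single enantiomers.

**Route**

Step 1
Reactants: 1 (2S)-hesperetin
Product: 2 (2S)-5-hydroxy-2-(3-hydroxy-4-methoxyphenyl)-4-oxo-3,4-dihydro-2H-chromen-7-yl trifluoromethanesulfonate
Conditions: PhNTf2 (1.05 equiv), Et3N (1.2 equiv), CH2Cl2, 0 → 20 °C
Reagents that add atoms: N-phenylbis(trifluoromethanesulfonimide), O=S(=O)(N(c1ccccc1)S(=O)(=O)C(F)(F)F)C(F)(F)F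
Why: Phenol O‑sulfonylation; the 7‑OH (para to the carbonyl, most acidic) reacts ahead of the chelated 5‑OH and the less acidic 3'‑OH, and C2 is not involved.

Step 2
Reactants: 2 hesperetin 7-triflate
Product: 3 (2S)-2-(3,4-dimethoxyphenyl)-5-methoxy-4-oxo-3,4-dihydro-2H-chromen-7-yl trifluoromethanesulfonate
Conditions: MeI (excess), Ag2O, CaSO4, CHCl3, 40 °C, dark
Reagents that add atoms: iodomethane, CI
Why: Purdie O‑methylation caps both remaining phenols (the chelated 5‑OH included) under weakly basic heterogeneous conditions, avoiding the retro‑oxa‑Michael opening and C2 racemisation that carbonate or alkoxide bases cause.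

Step 3
Reactants: 3 flavanone triflate
Product: 4 methyl (2S,3S)-2-(3,4-dimethoxyphenyl)-4-methoxy-6-(trifluoromethanesulfonyloxy)-2,3-dihydro-1-benzofuran-3-carboxylate (trans)
Conditions: I2 (0.25 equiv), LiClO4 (0.1 M), H2SO4 (cat.), HC(OMe)3/MeOH 4:1, undivided cell, graphite anode, Pt cathode, 5 mA cm−2, 2.5 F mol−1, 25 °C
Reagents that add atoms: methanol, CO; trimethyl orthoformate, COC(OC)OC (both serve as source of the ester OCH3)
Why: Proposed new method: in acidic orthoformate the ketone is ketalised/enolised and iodinated at C3 anti to the C2 aryl group by iodine held at low concentration, ionisation of that carbon–iodine bond (assisted by the antiperiplanar, oxygen‑rich ring A) triggers a 1,2‑aryl shift that forms the C3–C3a bond with inversion and leaves a dioxocarbenium ion that ends as the methyl ester, while iodide is re‑oxidised at the anode at a potential far below that of the dimethoxyarene and protons are reduced at the cathode; C2 is untouched and C3 comes out trans (3S); closest known reaction types are the iodine‑mediated anodic 1,2‑aryl shift of acyclic alkyl aryl ketones to methyl 2‑arylalkanoates in trimethyl orthoformate and the ring contraction of flavanones by stoichiometric trivalent thallium or trivalent iodine oxidants.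

Step 4
Reactants: 5 1-chloro-3,5-difluorobenzene; 6 methyl (2R,3S)-3-(4-methoxyphenyl)oxirane-2-carboxylate
Product: 9 (4-chloro-2-fluoro-6-methoxyphenyl)[(2R,3S)-3-(4-methoxyphenyl)oxiran-2-yl]methanone, via aryllithium 7 (not isolated), via difluoro epoxy ketone 8 (not isolated)
Conditions: 5, n-BuLi, THF, −78 °C; add 6, −78 °C; then DMPU, −78 → 20 °C
Reagents that add atoms: none
Why: Ortho‑lithiation between the two fluorines, single acylation of the hindered aryllithium by the glycidic ester, then nucleophilic aromatic substitution of one carbonyl‑activated ortho‑fluorine by the lithium methoxide just released; both epoxide stereocentres are untouched.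

Step 5
Reactants: 9 fluoro methoxy epoxy ketone
Product: 10 (3R)-1-(4-chloro-2-fluoro-6-methoxyphenyl)-3-hydroxy-3-(4-methoxyphenyl)propan-1-one
Conditions: SmI2 (2.5 equiv), THF/MeOH 3:1, −90 °C
Reagents that add atoms: none
Why: Reductive opening of an α,β‑epoxy ketone (ketyl formation, cleavage of the α carbon–oxygen bond) gives the aldol; the benzylic carbon–oxygen bond and its configuration are kept (the descriptor changes only because C2 loses its oxygen).

Step 6
Reactants: 10 β-hydroxy ketone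
Product: 11 (2R)-7-chloro-5-methoxy-2-(4-methoxyphenyl)-2,3-dihydro-4H-chromen-4-one
Conditions: NaH (1.05 equiv), THF/DMF, 0 °C
Reagents that add atoms: none
Why: Intramolecular nucleophilic aromatic substitution (6‑exo) of the carbonyl‑activated ortho‑fluorine by the benzylic alkoxide closes the pyranone with retention at C2, since the carbon–oxygen bond of the stereocentre is never broken; the single equivalent of base ends as NaF, so none is left to open the flavanone.

Step 7
Reactants: 11 (2R)-flavanone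
Product: 13 (2R,3R)-6-chloro-4-methoxy-2-(4-methoxyphenyl)-2,3-dihydro-1-benzofuran-3-carboxylic acid (trans), via methyl ester 12 (not isolated)
Conditions: I2 (0.25 equiv), LiClO4, H2SO4 (cat.), HC(OMe)3/MeOH 4:1, undivided cell, graphite anode, Pt cathode, 5 mA cm−2, 2.5 F mol−1, 25 °C; extractive work-up, then Me3SnOH, ClCH2CH2Cl, 80 °C; 1 M HCl work-up
Reagents that add atoms: methanol, CO; trimethyl orthoformate, COC(OC)OC (source of the OCH3 of 12); trimethyltin hydroxide, C[Sn](C)(C)O (hydroxyl oxygen of 13)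
Why: Proposed new method: the same iodide‑mediated anodic ring contraction as in step 3 (C3 iodination anti to the C2 aryl group, ionisation with 1,2‑shift of ring A forming the C3–C3a bond, anodic re‑oxidation of iodide; closest known reaction types are the iodine‑mediated anodic 1,2‑aryl shift of alkyl aryl ketones in trimethyl orthoformate and the flavanone ring contraction by trivalent thallium or trivalent iodine oxidants) gives the trans ester with C2 untouched, and near‑neutral Me3SnOH ester cleavage then frees the acid without enolate formation.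

Step 8
Reactants: 13 unit 1 carboxylic acid; 4 unit 2 aryl triflate
Product: 14 methyl (2S,3S)-6-[(2R,3R)-6-chloro-4-methoxy-2-(4-methoxyphenyl)-2,3-dihydro-1-benzofuran-3-yl]-2-(3,4-dimethoxyphenyl)-4-methoxy-2,3-dihydro-1-benzofuran-3-carboxylate
Conditions: Ir[dF(CF3)ppy]2(dtbbpy)PF6 (1 mol%), NiBr2·glyme (10 mol%), dtbbpy (15 mol%), Cs2CO3 (1.0 equiv), DMF, blue LEDs (450 nm), 25 °C
Reagents that add atoms: none
Why: Metallaphotoredox decarboxylative arylation: the carboxylate is oxidised by the excited iridium photocatalyst to the benzylic C3 radical, which the arylnickel species formed from the triflate captures on the face anti to the C2 aryl group, so C3 of unit 1 is set trans (3R) under control of the bought C2.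

Step 9
Reactants: 14 coupled methyl ester
Product: 15 (2S,3S)-6-[(2R,3R)-6-chloro-4-methoxy-2-(4-methoxyphenyl)-2,3-dihydro-1-benzofuran-3-yl]-2-(3,4-dimethoxyphenyl)-4-methoxy-2,3-dihydro-1-benzofuran-3-carboxylic acid
Conditions: Me3SnOH, ClCH2CH2Cl, 80 °C; 1 M HCl work-up
Reagents that add atoms: trimethyltin hydroxide, C[Sn](C)(C)O
Why: Near‑neutral ester cleavage with Me3SnOH avoids the ester enolate and with it ring opening or epimerisation of the dihydrobenzofuran.

Step 10
Reactants: 15 coupled acid; 16 1-bromo-3,5-dimethoxybenzene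
Product: 17 (2R,3R)-6-chloro-3-[(2S,3S)-2-(3,4-dimethoxyphenyl)-3-(3,5-dimethoxyphenyl)-4-methoxy-2,3-dihydro-1-benzofuran-6-yl]-4-methoxy-2-(4-methoxyphenyl)-2,3-dihydro-1-benzofuran
Conditions: Ir[dF(CF3)ppy]2(dtbbpy)PF6 (1 mol%), NiBr2·glyme (10 mol%), dtbbpy (15 mol%), Cs2CO3 (1.0 equiv), DMF, blue LEDs (450 nm), 25 °C
Reagents that add atoms: none
Why: Second metallaphotoredox decarboxylative arylation; the C3 radical of unit 2 is arylated anti to the C2 dimethoxyphenyl group, giving the trans (3S) centre, and the electron‑rich aryl chloride is left alone by nickel.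

Step 11
Reactants: 17 aryl chloride; 18 4-methoxystyrene
Product: 19 (2R,3R)-3-[(2S,3S)-2-(3,4-dimethoxyphenyl)-3-(3,5-dimethoxyphenyl)-4-methoxy-2,3-dihydro-1-benzofuran-6-yl]-4-methoxy-2-(4-methoxyphenyl)-6-[(E)-2-(4-methoxyphenyl)ethenyl]-2,3-dihydro-1-benzofuran
Conditions: Pd2(dba)3 (2.5 mol%), P(t-Bu)3·HBF4 (10 mol%), Cs2CO3, 1,4-dioxane, 110 °C
Reagents that add atoms: none
Why: Mizoroki–Heck reaction of the aryl chloride gives the E‑stilbene; it follows the last light‑driven step so that the stilbene never meets a triplet sensitiser.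

Step 12
Reactants: 19 octamethyl ether
Product: 20 4-[(E)-2-{(2R,3R)-3-[(2S,3S)-2-(3,4-dihydroxyphenyl)-3-(3,5-dihydroxyphenyl)-4-hydroxy-2,3-dihydro-1-benzofuran-6-yl]-4-hydroxy-2-(4-hydroxyphenyl)-2,3-dihydro-1-benzofuran-6-yl}ethenyl]phenol
Conditions: BBr3 (16 equiv), CH2Cl2, −78 → 0 °C; then MeOH, H2O
Reagents that add atoms: none
Why: Lewis‑acid cleavage of all eight aryl methyl ethers; no stereocentre takes part.

**Compound list**

1 | (2S)-hesperetin, (2S)-5,7-dihydroxy-2-(3-hydroxy-4-methoxyphenyl)-2,3-dihydro-4H-chromen-4-one | COc1ccc(cc1O)[C@@H]1CC(=O)c2c(O)cc(O)cc2O1 | starting material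
2 | (2S)-5-hydroxy-2-(3-hydroxy-4-methoxyphenyl)-4-oxo-3,4-dihydro-2H-chromen-7-yl trifluoromethanesulfonate | COc1ccc(cc1O)[C@@H]1CC(=O)c2c(O)cc(OS(=O)(=O)C(F)(F)F)cc2O1 | intermediate
3 | (2S)-2-(3,4-dimethoxyphenyl)-5-methoxy-4-oxo-3,4-dihydro-2H-chromen-7-yl trifluoromethanesulfonate | COc1ccc(cc1OC)[C@@H]1CC(=O)c2c(OC)cc(OS(=O)(=O)C(F)(F)F)cc2O1 | intermediate
4 | methyl (2S,3S)-2-(3,4-dimethoxyphenyl)-4-methoxy-6-(trifluoromethanesulfonyloxy)-2,3-dihydro-1-benzofuran-3-carboxylate (trans) | FC(F)(F)S(=O)(=O)Oc1cc(OC)c2c(c1)O[C@H](c1ccc(OC)c(OC)c1)[C@H]2C(=O)OC | intermediate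
5 | 1-chloro-3,5-difluorobenzene | Fc1cc(Cl)cc(F)c1 | starting material
6 | methyl (2R,3S)-3-(4-methoxyphenyl)oxirane-2-carboxylate (trans glycidate) | COC(=O)[C@@H]1O[C@H]1c1ccc(OC)cc1 | starting material
7 | (4-chloro-2,6-difluorophenyl)lithium | [Li]c1c(F)cc(Cl)cc1F | intermediate
8 | (4-chloro-2,6-difluorophenyl)[(2R,3S)-3-(4-methoxyphenyl)oxiran-2-yl]methanone | O=C(c1c(F)cc(Cl)cc1F)[C@@H]1O[C@H]1c1ccc(OC)cc1 | intermediate
9 | (4-chloro-2-fluoro-6-methoxyphenyl)[(2R,3S)-3-(4-methoxyphenyl)oxiran-2-yl]methanone | COc1cc(Cl)cc(F)c1C(=O)[C@@H]1O[C@H]1c1ccc(OC)cc1 | intermediate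
10 | (3R)-1-(4-chloro-2-fluoro-6-methoxyphenyl)-3-hydroxy-3-(4-methoxyphenyl)propan-1-one | COc1cc(Cl)cc(F)c1C(=O)C[C@@H](O)c1ccc(OC)cc1 | intermediate
11 | (2R)-7-chloro-5-methoxy-2-(4-methoxyphenyl)-2,3-dihydro-4H-chromen-4-one | COc1ccc(cc1)[C@H]1CC(=O)c2c(OC)cc(Cl)cc2O1 | intermediate
12 | methyl (2R,3R)-6-chloro-4-methoxy-2-(4-methoxyphenyl)-2,3-dihydro-1-benzofuran-3-carboxylate (trans) | Clc1cc(OC)c2c(c1)O[C@@H](c1ccc(OC)cc1)[C@@H]2C(=O)OC | intermediate
13 | (2R,3R)-6-chloro-4-methoxy-2-(4-methoxyphenyl)-2,3-dihydro-1-benzofuran-3-carboxylic acid (trans) | Clc1cc(OC)c2c(c1)O[C@@H](c1ccc(OC)cc1)[C@@H]2C(=O)O | intermediate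
14 | methyl (2S,3S)-6-[(2R,3R)-6-chloro-4-methoxy-2-(4-methoxyphenyl)-2,3-dihydro-1-benzofuran-3-yl]-2-(3,4-dimethoxyphenyl)-4-methoxy-2,3-dihydro-1-benzofuran-3-carboxylate | Clc1cc(OC)c2c(c1)O[C@@H](c1ccc(OC)cc1)[C@@H]2c1cc(OC)c2c(c1)O[C@H](c1ccc(OC)c(OC)c1)[C@H]2C(=O)OC | intermediate
15 | (2S,3S)-6-[(2R,3R)-6-chloro-4-methoxy-2-(4-methoxyphenyl)-2,3-dihydro-1-benzofuran-3-yl]-2-(3,4-dimethoxyphenyl)-4-methoxy-2,3-dihydro-1-benzofuran-3-carboxylic acid | Clc1cc(OC)c2c(c1)O[C@@H](c1ccc(OC)cc1)[C@@H]2c1cc(OC)c2c(c1)O[C@H](c1ccc(OC)c(OC)c1)[C@H]2C(=O)O | intermediate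
16 | 1-bromo-3,5-dimethoxybenzene | COc1cc(Br)cc(OC)c1 | starting material
17 | (2R,3R)-6-chloro-3-[(2S,3S)-2-(3,4-dimethoxyphenyl)-3-(3,5-dimethoxyphenyl)-4-methoxy-2,3-dihydro-1-benzofuran-6-yl]-4-methoxy-2-(4-methoxyphenyl)-2,3-dihydro-1-benzofuran | Clc1cc(OC)c2c(c1)O[C@@H](c1ccc(OC)cc1)[C@@H]2c1cc(OC)c2c(c1)O[C@H](c1ccc(OC)c(OC)c1)[C@H]2c1cc(OC)cc(OC)c1 | intermediate
18 | 4-methoxystyrene (1-ethenyl-4-methoxybenzene) | C=Cc1ccc(OC)cc1 | starting material
19 | octamethyl ether of the target, (2R,3R)-3-[(2S,3S)-2-(3,4-dimethoxyphenyl)-3-(3,5-dimethoxyphenyl)-4-methoxy-2,3-dihydro-1-benzofuran-6-yl]-4-methoxy-2-(4-methoxyphenyl)-6-[(E)-2-(4-methoxyphenyl)ethenyl]-2,3-dihydro-1-benzofuran | COc1ccc(/C=C/c2cc(OC)c3c(c2)O[C@@H](c2ccc(OC)cc2)[C@@H]3c2cc(OC)c3c(c2)O[C@H](c2ccc(OC)c(OC)c2)[C@H]3c2cc(OC)cc(OC)c2)cc1 | intermediate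
20 | CNP0107857.3, 4-[(E)-2-{(2R,3R)-3-[(2S,3S)-2-(3,4-dihydroxyphenyl)-3-(3,5-dihydroxyphenyl)-4-hydroxy-2,3-dihydro-1-benzofuran-6-yl]-4-hydroxy-2-(4-hydroxyphenyl)-2,3-dihydro-1-benzofuran-6-yl}ethenyl]phenol | Oc1ccc(/C=C/c2cc(O)c3c(c2)O[C@@H](c2ccc(O)cc2)[C@@H]3c2cc(O)c3c(c2)O[C@H](c2ccc(O)c(O)c2)[C@H]3c2cc(O)cc(O)c2)cc1 | target

**Step count and risks**

Total step count: 12. Longest linear sequence: 9 steps (steps 4 to 12, from 5 and 6); the hesperetin branch (steps 1 to 3) joins at step 8.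

Three steps most likely to fail:

1. Step 3, the new anodic ring contraction (step 7 applies the same reaction to 11). A 2,3‑shift of the dimethoxyphenyl ring (isoflavone formation), dehydrogenation to the flavone, or sluggish enolisation of the donor‑deactivated ketone could take over. The fallback uses known chemistry, sets out from 3 and comes back at 4. Detrifluoroacetylative diazo transfer (LiHMDS, CF3CO2CH2CF3, THF, −78 °C; then MsN3, Et3N, MeCN) passes through the 3‑trifluoroacetyl ketone F1 and gives the 3‑diazo flavanone F2. Photochemical Wolff rearrangement (365 nm, MeOH) contracts the ring to the methyl ester, formed in part as the cis epimer F3. Catalytic DBU in MeOH equilibrates the mixture to the trans ester 4, where the route resumes.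

2. Step 8, the fragment union. The C3 radical is flanked by the C4 methoxy group and the C2 aryl group, the electron‑rich aryl triflate adds slowly to nickel, and the ester of 4 is sensitive to carbonate. The fallback sets out from 13 and 4 and comes back at 14, reversing the polarity of unit 2 and dropping the photocatalyst. Acid 13 is turned into its N‑hydroxyphthalimide ester F4 (N‑hydroxyphthalimide, DIC, cat. DMAP, CH2Cl2). Triflate 4 is borylated to the arylboronic acid F5 (B2(OH)4, Pd(OAc)2/XPhos, KOAc, EtOH, 80 °C). Thermal nickel‑catalysed decarboxylative coupling of the redox‑active ester with the boronic acid (NiCl2·6H2O, bathophenanthroline, Et3N, 1,4‑dioxane/DMF, 75 °C) then gives 14, again trans by approach anti to the C2 aryl group.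

3. Step 12, the eightfold demethylation. The hydrogen bromide released can protonate the electron‑rich stilbene and trigger Friedel–Crafts cyclisation onto the neighbouring resorcinol rings. The fallback sets out from 17 and comes back at 20, removing the methyl groups before the alkene exists. BBr3 (CH2Cl2, −78 → 0 °C) on 17 gives the heptaphenol chloride F6. Ac2O/pyridine gives the heptaacetate F7. Heck reaction with 4‑acetoxystyrene (Pd2(dba)3, P(t‑Bu)3·HBF4, Cy2NMe, 1,4‑dioxane, 100 °C) gives the octaacetate F8. K2CO3 in MeOH at 0 °C under argon then releases 20.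

**Further compounds**

F1 | step 3 | (2R)-2-(3,4-dimethoxyphenyl)-4-hydroxy-5-methoxy-3-(trifluoroacetyl)-2H-chromen-7-yl trifluoromethanesulfonate (enol form of the 3-trifluoroacetyl ketone; C2 unchanged in space) | COc1ccc(cc1OC)[C@@H]1C(C(=O)C(F)(F)F)=C(O)c2c(OC)cc(OS(=O)(=O)C(F)(F)F)cc2O1
F2 | step 3 | (2R)-3-diazo-2-(3,4-dimethoxyphenyl)-5-methoxy-4-oxo-3,4-dihydro-2H-chromen-7-yl trifluoromethanesulfonate (C2 unchanged in space) | COc1ccc(cc1OC)[C@@H]1C(=[N+]=[N-])C(=O)c2c(OC)cc(OS(=O)(=O)C(F)(F)F)cc2O1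
F3 | step 3 | methyl (2S,3R)-2-(3,4-dimethoxyphenyl)-4-methoxy-6-(trifluoromethanesulfonyloxy)-2,3-dihydro-1-benzofuran-3-carboxylate (cis) | FC(F)(F)S(=O)(=O)Oc1cc(OC)c2c(c1)O[C@H](c1ccc(OC)c(OC)c1)[C@@H]2C(=O)OC
F4 | step 8 | 1,3-dioxoisoindolin-2-yl (2R,3R)-6-chloro-4-methoxy-2-(4-methoxyphenyl)-2,3-dihydro-1-benzofuran-3-carboxylate | Clc1cc(OC)c2c(c1)O[C@@H](c1ccc(OC)cc1)[C@@H]2C(=O)ON1C(=O)c2ccccc2C1=O
F5 | step 8 | [(2S,3S)-2-(3,4-dimethoxyphenyl)-4-methoxy-3-(methoxycarbonyl)-2,3-dihydro-1-benzofuran-6-yl]boronic acid | OB(O)c1cc(OC)c2c(c1)O[C@H](c1ccc(OC)c(OC)c1)[C@H]2C(=O)OC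
F6 | step 12 | 4-[(2S,3S)-6-[(2R,3R)-6-chloro-4-hydroxy-2-(4-hydroxyphenyl)-2,3-dihydro-1-benzofuran-3-yl]-3-(3,5-dihydroxyphenyl)-4-hydroxy-2,3-dihydro-1-benzofuran-2-yl]benzene-1,2-diol | Clc1cc(O)c2c(c1)O[C@@H](c1ccc(O)cc1)[C@@H]2c1cc(O)c2c(c1)O[C@H](c1ccc(O)c(O)c1)[C@H]2c1cc(O)cc(O)c1
F7 | step 12 | heptaacetate of F6 (all seven phenols acetylated) | Clc1cc(OC(C)=O)c2c(c1)O[C@@H](c1ccc(OC(C)=O)cc1)[C@@H]2c1cc(OC(C)=O)c2c(c1)O[C@H](c1ccc(OC(C)=O)c(OC(C)=O)c1)[C@H]2c1cc(OC(C)=O)cc(OC(C)=O)c1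
F8 | step 12 | octaacetate of the target 20 | CC(=O)Oc1ccc(/C=C/c2cc(OC(C)=O)c3c(c2)O[C@@H](c2ccc(OC(C)=O)cc2)[C@@H]3c2cc(OC(C)=O)c3c(c2)O[C@H](c2ccc(OC(C)=O)c(OC(C)=O)c2)[C@H]3c2cc(OC(C)=O)cc(OC(C)=O)c2)cc1
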